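common to all: initiator 5 mol%
- teal: free monomer 5 mM; protic impurity 5 mM; the very flask that is asked about, followed so far
- flask: free monomer 5.0 mM; protic impurity 5.00 mM; time 6.0 min
teal run (percent of the free monomer charged)

| time / min | monomer in chains / % | free monomer / % |
|---|---|---|
| 0.333 | 11.5 | 69.8 |
| 0.833 | 23.0 | 40.1 |
| 1.50 | 36.8 | 18.1 |
| 2.50 | 46.7 | 5.1 |

(scatter of a reading: 1 percentage point)
- the average divides the monomer in chains by the number of chains begun, living and dead together
- the earlier runs do not show the number of chains; that part of a forecast is a guess
1. whether the average number of monomer units in a chain (chains begun, living or dead) reaches 6.0 by 6.0 min (yes / no)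
2. average number of monomer units in a chain (chains begun, living or dead) at 6.0 min

I decided to follow this flask by the fraction of free monomer left, because the teal run is this very flask, and its last reading, at 2.50 min, has 5.10 % of the charge left and 46.7 % in chains. So the chain share, monomer in chains over free monomer reacted, read 0.492. Between the last two readings the free monomer fell, roughly pseudo-first-order, at 1.27 min⁻¹, which leaves 0.0606 % at 6.0 min, so nearly all will have reacted. The readings do not show the number of chains, so I guessed one chain per initiator charged, and chain share times fraction reacted over loading gave 9.84, the floor length, which is the length if each initiator begins one chain. On that guess the wanted 6.0 needs 0.300 of the charge in chains, and the reading at 1.50 min, 36.8 %, was already more than that, so I answered yes.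

The weak link was the constant share. Across the last two readings the chains gained 9.9 percentage points while the free monomer lost 13 points, a later share of 0.762, more than 0.492, though each reading carries a scatter of 1 point. Spending the remainder at that share put 0.505 in chains and the floor at 10.1, and I committed to that.

The forecast gave yes and 10.5, “higher if initiation is incomplete”.

The flask gives yes and 11.7.

    free monomer + initiator → living end + monomer in chains (k = 8.90 L mol⁻¹ s⁻¹)
    free monomer + living end → monomer in chains + living end, rate k2*[living end]*[free monomer] (k = 57.0 L mol⁻¹ s⁻¹)
    2 initiator → spent initiator (k = 17.0 L mol⁻¹ s⁻¹)
    protic impurity + free monomer → quenched substrate (k = 2.70 L mol⁻¹ s⁻¹)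

The flask's 11.7 stands above both my floors, 9.84 and 10.1, and the floor taken on its own 48.2 % in chains at 6.0 min is 9.65, while living end holds 0.205 mM of the 0.250 mM of initiator charged. At 0.468 min free monomer in this flask went to quenched substrate 1.2 times as fast as it went into chains by growth on the living end, a ratio of that moment. At 6.0 min the flask holds 51.6 % as quenched substrate, with 48 % of the protic impurity remaining.

The earlier runs and the new flask come from a simulation on assumed constants, noise included.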